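- I decided to count incoming ligand before looking at any clock, since Thursday's flask was charged with less of it than of starting complex.

the same everywhere: starting complex 1.1 M

|  | incoming ligand | remark | time |
|---|---|---|---|
| Thursday's | 0.55 M | the very flask that is asked about, followed so far |  |
| Saturday's | 0.28 M | run made earlier |  |
| flask | 0.550 M |  | 15 d |

| run | time / d | complex with one exchanged / % | complex with two exchanged / % | starting complex / % |
|---|---|---|---|---|
| Thursday's | 1.04 | 31.3 | 7.1 | 60.7 |
| Thursday's | 2.50 | 31.1 | 6.5 | 60.5 |
| Thursday's | 5.00 | 31.7 | 6.5 | 61.2 |
| Thursday's | 8.00 | 31.8 | 6.7 | 62.3 |
| Saturday's | 2.50 | 20.3 | 2.4 | 77.6 |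
| Saturday's | 5.00 | 20.1 | 2.4 | 77.5 |
| Saturday's | 8.00 | 20.0 | 2.1 | 77.4 |
| Saturday's | 10.0 | 20.0 | 2.1 | 77.2 |

(scatter of a reading: 0.3 percentage points)
* at 15 d, what has stopped the reaction, if anything has (all of the starting complex has reacted / it is still moving / the incoming ligand has run out first)
* amount of complex with one exchanged at 15 d, in percent of the starting complex charged
* amount of complex with two exchanged at 15 d, in percent of the starting complex charged
* amount of complex with one exchanged if the flask were left three thousand times as long, in percent of the starting complex charged
- what was read earlier has a scatter of 0.3 percentage points, one standard deviation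
- the reaction counts as stopped when no species that holds the starting complex changes by six tenths of a point or more over the second half of the time

- Thursday's flask had an exchange budget m of 0.500, meaning the incoming ligand charged per starting complex charged, the mean number of exchanges a complex can receive.
- My first estimate put that mean in place of the separate curves. If ligand lands at random, as with equally fast steps, the untouched share is the exponential of minus m; multiplying by m gives one exchange, and by m squared over two gives two exchanges. That gave 60.7%, 30.3% and 7.58%.
- Equal speed was only my assumption, so I tried Saturday's flask: its budget of 0.255 gave 77.5% starting complex, and its readings average 77.4%.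
- But Thursday's readings of complex with one exchanged average 31.5%, which is 1.1 percentage points over my estimate, against a scatter of 0.3 points. For the numbers I therefore kept Thursday's averages, with 6.70% for complex with two exchanged.
- Was ligand still left? Thursday's budget is 50.0% of the complex charged, and the read complexes account for 44.9%, counting two per complex with two exchanged. Complexes with three exchanged, reckoned the same way and counted three per complex, take 3.79% of the budget, leaving 1.3 points unplaced. Starting complex read 1.6 points higher at the last reading than at the first, so I saw no further consumption in those readings and took incoming ligand as the limiting reagent.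
- The forecast said the incoming ligand has run out first, with 31.6% (31% to 32.2%) of complex with one exchanged, 6.7% (6.2% to 7.2%) of complex with two exchanged, and 31.6% (29.5% to 33%) after a very long wait, expecting “15 d values near the plateau averages”.
- The simulation gave the incoming ligand has run out first, with 31.3%, 6.50%, and 31.3% after the very long wait.

    starting complex + incoming ligand → leaving ligand + complex with one exchanged (k = 1.00 × 10⁻⁴ M⁻¹ s⁻¹)
    complex with one exchanged + incoming ligand → leaving ligand + complex with two exchanged (k = 8.60 × 10⁻⁵ M⁻¹ s⁻¹)
    complex with two exchanged + incoming ligand → leaving ligand + complex with three exchanged (k = 1.10 × 10⁻⁴ M⁻¹ s⁻¹)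
    2 incoming ligand → self-condensation product (k = 6.90 × 10⁻⁶ M⁻¹ s⁻¹)

- Thursday's flask held 0% of its incoming ligand at 15.0 d, and starting complex stood at 61%. With the supply kept from shrinking, conversion of starting complex reached 100% instead of 39.1%, so that shrinking supply stopped this flask. A neighbour charged with 1.4 M of incoming ligand has a budget of 1.27, which gives 28.1% starting complex and 35.7% complex with one exchanged; that flask held 28.4% and 39.1%.

All runs stem from a simulated flask on assumed constants, and the scatter is random.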